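## Structural features

The target is a 2,2-disubstituted 6-hydroxychroman: a benzene ring (ring A) fused through C4a and C8a to a dihydropyran (ring B), with the phenolic hydroxyl at C6, para to the ring oxygen O1. C2 carries a methyl group and a (1E,3E)-4-methylhexa-1,3-dienyl chain (C1' to C6'), whose far end is bonded to C1 of a 2,6,6-trimethylcyclohexene (ring C). C2 is the only stereocentre and is R (priorities O1 > C1' > C3 > CH3). It is fully substituted, has no hydrogen and no stereogenic neighbour to relay from. The two chain alkenes, C1'=C2' (disubstituted) and C3'=C4' (trisubstituted), are conjugated and both E.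

Fragile points are the hydroquinone monoether of ring A, which oxidises easily (above all as the phenoxide), and the C2–O1 bond, which is tertiary, allylic to the diene and prone to ionise under acid. The diene and the tetrasubstituted alkene of ring C can also isomerise or cyclise under acid. The real difficulty is to make the oxygen-bearing quaternary C2 as one enantiomer and then attach a geometrically pure diene without acid.

The key step exploits the fact that C2, with O1, its methyl group and C1', is the α-carbon of an O-arylated lactic acid. Ring B then needs only the C2–C3 bond to a two-carbon ortho arm (C3, C4) on ring A, and the carboxyl carbon is C1' in latent form.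

## Logic of the disconnections

**20 ⇒ 19.** The O–Si bond on the C6 oxygen is cut. The phenol stays silylated from the first step to the last because a free hydroquinone monoether would quench the organometallic reagents and is easily oxidised. The gain is only one of protection state. The forward step must be a fluoride cleavage neutral enough for the diene and the tertiary allylic ether.

**19 ⇒ 11 + 16.** The single bond C2'–C3' between the two alkenes is cut. This splits the molecule into a chroman half and a terpenoid half of similar size. Each alkene geometry then comes from a syn addition to an alkyne: C1'=C2' from 11, and C3'=C4' from 14 by way of 16. The forward step must join two sp2 carbons with retention at both, without acid or strong base.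

**16 ⇒ 14 ⇒ 12.** In 16 the C–I bond and the bond from C4' to its methyl group are cut together (retro-carbometalation), which gives 14. The triple bond of 14 is traced back to the acetyl group of 12. Two operations thus reach a commercial ketone that already holds ring C, C5' and C6'. The forward steps need enolisation toward the methyl group only, and a syn, terminal-selective methylmetalation.

**11 ⇒ 10 ⇒ 9.** C2' is removed from 11 (one-carbon homologation of an aldehyde), and the formyl group of 10 is returned to the ester of 9, whose carboxyl carbon is C1'. C2 has no hydrogen, so these steps cannot scramble it. The forward steps must stop at the aldehyde oxidation level and must make the alkyne without methanolic base, which would strip the aryl silyl ether.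

**9 ⇒ 8.** The C2–C3 bond is cut. Ring B opens and the quaternary stereocentre becomes the tertiary α-carbon of an aryloxypropanoate. This is the decisive simplification, because it turns an oxygenated quaternary centre into a lactate ether. The forward step demands that the enolate of 8, which no longer has a carbon stereocentre, still closes the ring on one face only.

**8 ⇒ 7 ⇒ 5.** The C–Br bond is returned to C–OH, and the primary alcohol to a vinyl group (retro-hydroboration). The two-carbon arm is thus carried as an alkene that is inert until needed. The forward steps need anti-Markovnikov hydration beside a methyl ester, and conditions that neither saponify nor epimerise the α-aryloxy ester.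

**5 ⇒ 3 + 4.** The bond between the aryl oxygen and the α-carbon is cut. This exposes a phenol and the chiral-pool hydroxy ester 4, so the stereocentre is bought. The forward etherification must go with clean inversion, so 4 has the configuration opposite to that of 5.

**3 ⇒ 2 ⇒ 1.** The vinyl C=C is cut back to the formyl group of 2, and the O–Si bond of 2 back to 1. The olefination is placed before the etherification so that the basic ylide never meets the lactate stereocentre. The forward steps need a silylation that tells the two hydroxyls of 1 apart, and an olefination that tolerates a free phenol.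

## Other disconnections considered

**Alternative 1:** The cut removes ring A: C8a–C4a, C5–C6 and C6–C7 are broken. Ring B opens at the same time, because the alkyne that supplies C4a and C5 hangs from the carbene oxygen through C2, C3 and C4.

- Forward key step: the chromium carbene pentacarbonyl{1-[(R)-3-methylhept-1-en-6-yn-3-yloxy]prop-2-en-1-ylidene}chromium A2 would be heated. The tethered alkyne and one CO insert and the dienylketene closes to the hydroquinone monoether (Dötz benzannulation), trapped as (R)-2-methyl-6-(trimethylsilyloxy)-2-vinylchroman A1. The alkoxy group of A2 is (R)-3-methylhept-1-en-6-yn-3-ol A3, which would come in two operations from (R)-linalool A4 (ozonolysis of the trisubstituted alkene, then alkyne homologation).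
- In favour: C2 is bought with the right four substituents, is never deprotonated or ionised, and two rings with the para oxygen pattern arise in one step.
- Against here: attaching a tertiary alkoxide to a chromium acylate is the least favourable case of carbene alkoxylation. An unsubstituted vinylcarbene is prone to polymerisation and conjugate addition. A full equivalent of Cr(CO)6 is consumed. The benzannulation has competing channels (cyclopentannulation, furan and cyclobutenone formation). The optical purity of natural A4 varies. The vinyl group of A1 sits on a quaternary carbon and would in practice be cut back to an aldehyde, so the route would rejoin the chosen one at the level of 10 with no saving in chain extension.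
- Comparison: on structure the two plans deliver equivalent C2 building blocks. On mechanism the alternative is the better on stereochemical security, since it needs no relay through a short-lived intermediate, but the weaker on chemoselectivity and on access to its key intermediate. On step economy it is about equal (roughly six operations to an aldehyde of the type of 10, against seven).

**Alternative 2:** The cut is the C3=C4 double bond of a 2H-chromene, with C1'=C2' kept as a vinyl group on C2. The stereocentre vanishes in the precursor 4-benzyloxy-1-[(3-methylpenta-1,4-dien-3-yl)oxy]-2-vinylbenzene A6, which carries two enantiotopic vinyl groups.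

- Forward key step: the chiral hexavalent molybdenum alkylidene Mo(N-2,6-iPr2C6H3)(CHCMe2Ph)(3,3'-di-tert-butyl-5,5',6,6'-tetramethylbiphenyl-2,2'-diolate) would engage the styrene, select one of the two vinyls and release ethylene. The product would be (S)-6-benzyloxy-2-methyl-2-vinyl-2H-chromene A5; the S descriptor follows from the ring alkene and corresponds to the spatial arrangement of the target.
- In favour: catalytic, reagent-controlled enantioselection in an irreversible ring closure, either enantiomer by choice of the diolate, no racemisable intermediate, and both C1' and C2' present in the product.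
- Against here: A6 is a tertiary, doubly allylic aryl ether. Neither SN2 nor Mitsunobu etherification can make it, arylation of the tertiary alkoxide is sluggish, and such an ether is set up for ionisation and aromatic Claisen rearrangement. The molybdenum complex needs rigorous exclusion of air and water. After ring closure, C3=C4 must be saturated beside a terminal vinyl (or, later, the diene). The benzyl ether cannot be removed by hydrogenolysis once the diene is present.
- Comparison: on structure the alternative is the better in keeping C2' and needing no redox adjustment at C1', but the worse in leaving an extra alkene in ring B and a protecting group ill-matched to the end game. On mechanism it is the equal or the better, because enantioselection does not depend on a race against bond rotation. On step economy it is at best equal, since what is saved in the ring synthesis is spent on telling three alkenes apart.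

**Alternative 3:** The cut takes C4 out of ring B (bonds C3–C4 and C4–C4a). This leaves the five-membered ketone (S)-2-methyl-5-(triisopropylsilyloxy)-2-vinylbenzofuran-3(2H)-one A8, in which the quaternary carbon already exists.

- Forward key step: Me3SiCHN2 activated by Sc(OTf)3 would add to the carbonyl, and the aryl carbon would migrate with loss of dinitrogen. After desilylation of the α-silyl ketone this would give (S)-2-methyl-6-(triisopropylsilyloxy)-2-vinylchroman-3-one A7.
- In favour: the stereocentre is neither formed nor touched in the key step, since the migrating terminus is the aryl carbon and C2 has no hydrogen. Strain release and the poor migratory aptitude of an oxygen-bearing tertiary carbon support the required regiochemistry. The vinyl group is in place.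
- Against here: the C3 carbonyl has no counterpart in the target. Removing it next to a quaternary centre, beside a vinyl group and an acid-labile tertiary allylic ether, costs two or three steps (reduction, thiocarbonyl derivative, radical deoxygenation). Double homologation and epoxide formation compete. Above all, A8 must first be made as one enantiomer, so the asymmetric problem is only moved to an earlier, undefined step.
- Comparison: on structure the chosen plan is better matched, because 9 has ring B at the right oxidation level. On mechanism the ring expansion is the better on configurational safety during the key step, but it leaves the origin of chirality open. On step economy it is the weaker by about three steps.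

Key step: step 6

Assumption: the relay in step 6 is taken to go with retention (the new C–C bond forms on the face the proton left), as is usual for potassium enolates of this kind in DMF-containing media. On that basis (S)-8 gives (R)-9. Were the sense opposite, the configuration of the chiral-pool building block in step 3 would be reversed and nothing else would change.

## Route

Step 1
Reactants: 1 2,5-dihydroxybenzaldehyde
Product: 2 5-(tert-butyldimethylsilyloxy)-2-hydroxybenzaldehyde
Conditions: TBSCl (1.05 equiv), imidazole (2.2 equiv), CH2Cl2, 0 °C
Reagents that add atoms: tert-butyldimethylsilyl chloride, CC(C)(C)[Si](C)(C)Cl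
Why: Selective phenol silylation; the 2-hydroxyl is tied up in a hydrogen bond to the formyl group and flanked by it, so one equivalent of silyl chloride should go to the free, more nucleophilic 5-hydroxyl.

Step 2
Reactants: 2 5-(tert-butyldimethylsilyloxy)-2-hydroxybenzaldehyde
Product: 3 4-(tert-butyldimethylsilyloxy)-2-vinylphenol
Conditions: Ph3PCH3Br (2.3 equiv), NaN(SiMe3)2 (2.2 equiv), THF, 0 °C; then 2, 0 °C to rt; aq. NH4Cl
Reagents that add atoms: methyltriphenylphosphonium bromide, C[P+](c1ccccc1)(c1ccccc1)c1ccccc1.[Br-]
Why: Wittig methylenation of a salicylaldehyde; one equivalent of ylide takes the phenolic proton and the second olefinates the formyl group, and keeping the phosphonium salt in excess over the amide leaves no free amide base. No stereocentre is present yet.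

Step 3
Reactants: 3 4-(tert-butyldimethylsilyloxy)-2-vinylphenol; 4 methyl (R)-lactate
Product: 5 methyl (S)-2-[4-(tert-butyldimethylsilyloxy)-2-vinylphenoxy]propanoate
Conditions: PPh3 (1.3 equiv), DIAD (1.3 equiv), THF, 0 °C to rt
Reagents that add atoms: none
Why: Mitsunobu etherification; the phenoxide displaces the alkoxyphosphonium group of the activated α-hydroxy ester by SN2, so the R centre of 4 is inverted to S in 5 under neutral conditions.

Step 4
Reactants: 5 methyl (S)-2-[4-(tert-butyldimethylsilyloxy)-2-vinylphenoxy]propanoate
Product: 7 methyl (S)-2-[4-(tert-butyldimethylsilyloxy)-2-(2-hydroxyethyl)phenoxy]propanoate, via B-alkyl-9-borabicyclo[3.3.1]nonane 6 (not isolated)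
Conditions: 9-BBN (1.3 equiv), THF, 0 °C to rt; then 30% H2O2, 3 M aq. NaOAc, 0 °C to rt
Reagents that add atoms: hydrogen peroxide, OO
Why: Hydroboration–oxidation; the bulky borane adds boron to the terminal carbon of the styrene and leaves a methyl ester alone at room temperature, and the acetate-buffered peroxide oxidation should avoid saponifying or epimerising the α-aryloxy ester.

Step 5
Reactants: 7 methyl (S)-2-[4-(tert-butyldimethylsilyloxy)-2-(2-hydroxyethyl)phenoxy]propanoate
Product: 8 methyl (S)-2-[2-(2-bromoethyl)-4-(tert-butyldimethylsilyloxy)phenoxy]propanoate
Conditions: CBr4 (1.3 equiv), PPh3 (1.4 equiv), 2,6-lutidine (0.2 equiv), CH2Cl2, 0 °C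
Reagents that add atoms: carbon tetrabromide, BrC(Br)(Br)Br
Why: Appel bromination; bromide displaces the primary alkoxyphosphonium group under nearly neutral conditions, so the ester, the silyl ether and the lactate centre are not touched.

Step 6
Reactants: 8 methyl (S)-2-[2-(2-bromoethyl)-4-(tert-butyldimethylsilyloxy)phenoxy]propanoate
Product: 9 methyl (R)-6-(tert-butyldimethylsilyloxy)-2-methylchroman-2-carboxylate
Conditions: KN(SiMe3)2 (1.2 equiv), DMF–THF (1:1), 0.02 M, −78 °C, 30 min; AcOH in THF at −78 °C
Reagents that add atoms: none
Why: KN(SiMe3)2 removes the α-proton of 8 and gives a potassium ester enolate whose ortho-substituted aryl ring cannot lie in the enolate plane, so the enolate is chiral about the aryl C–O axis although its carbon stereocentre has gone. The enolate carbon then displaces bromide from the ortho arm (intramolecular SN2), forming C2–C3 and ring B in a 6-exo-tet closure. The closest known reaction type is the memory-of-chirality cyclisation of axially chiral ester enolates, established for alkylative ring closure of N-(ω-bromoalkyl) α-amino ester enolates (C–N axis) and for C–C ring closure of lactate aryl ether enolates (C–O axis). The configuration at C2 is controlled by the sense of the transient axis, which the lactate centre dictates because the proton leaves from the conformer that holds the ortho arm on the C–H face; bond formation on that same face amounts to retention and turns (S)-8 into (R)-9. The selectivity needed is ring closure faster than rotation about the C–O axis: the ortho arm retards the rotation, while −78 °C, the potassium counter-ion, DMF (a weakly aggregated, reactive enolate) and the rigid ortho tether favour the displacement. C-alkylation is preferred to O-alkylation, which would need an eight-membered transition state, and high dilution suppresses intermolecular Claisen condensation. Loss of HBr to the styrene is held back by the hindered amide base, the low temperature and the immediate consumption of the enolate.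

Step 7
Reactants: 9 methyl (R)-6-(tert-butyldimethylsilyloxy)-2-methylchroman-2-carboxylate
Product: 10 (R)-6-(tert-butyldimethylsilyloxy)-2-methylchroman-2-carbaldehyde
Conditions: iBu2AlH (1.1 equiv), CH2Cl2, −78 °C; MeOH, then aq. potassium sodium tartrate
Reagents that add atoms: none
Why: Partial ester reduction; the aluminium hemiacetal of an α-alkoxy ester is held at −78 °C by chelation to O1 and releases the aldehyde only on work-up, and C2 has no hydrogen and cannot epimerise.

Step 8
Reactants: 10 (R)-6-(tert-butyldimethylsilyloxy)-2-methylchroman-2-carbaldehyde
Product: 11 (R)-tert-butyl[(2-ethynyl-2-methylchroman-6-yl)oxy]dimethylsilane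
Conditions: Me3SiCHN2 (1.3 equiv), n-BuLi (1.25 equiv), THF, −78 °C; then 10, −78 °C to 0 °C
Reagents that add atoms: trimethylsilyldiazomethane, C[Si](C)(C)C=[N+]=[N-]
Why: Colvin rearrangement; lithiated trimethylsilyldiazomethane adds to the non-enolisable aldehyde, silanolate is eliminated, dinitrogen is lost and the alkylidene carbene undergoes a 1,2-hydride shift to the terminal alkyne. The conditions contain no methanolic carbonate, which would cleave the aryl silyl ether.

Step 9
Reactants: 12 dihydro-β-ionone
Product: 14 4-(2,6,6-trimethylcyclohex-1-en-1-yl)but-1-yne, via enol diethyl phosphate 13 (not isolated)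
Conditions: LiN(iPr)2 (1.05 equiv), THF, −78 °C; ClP(O)(OEt)2 (1.1 equiv), −78 °C to rt; then LiN(iPr)2 (2.3 equiv), −78 °C to rt; aq. NH4Cl
Reagents that add atoms: none
Why: Methyl ketone to terminal alkyne through the kinetic enol phosphate; the amide enolises toward the methyl group, the enolate is O-phosphorylated, and a second amide-induced elimination gives the alkyne, held as its acetylide so that it does not isomerise.

Step 10
Reactants: 14 4-(2,6,6-trimethylcyclohex-1-en-1-yl)but-1-yne
Product: 16 (E)-1-iodo-2-methyl-4-(2,6,6-trimethylcyclohex-1-en-1-yl)but-1-ene, via alkenyldimethylalane 15 (not isolated)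
Conditions: AlMe3 (2.0 equiv), Cp2ZrCl2 (0.25 equiv), CH2Cl2, 0 °C to rt; then I2 (1.2 equiv), THF, −30 °C to 0 °C
Reagents that add atoms: trimethylaluminium, C[Al](C)C; iodine, II
Why: Negishi zirconium-catalysed carboalumination; methyl and aluminium add syn across the terminal alkyne with aluminium at the terminal carbon, and iodinolysis with retention gives the E iodide. The tetrasubstituted ring alkene is inert.

Step 11
Reactants: 11 (R)-tert-butyl[(2-ethynyl-2-methylchroman-6-yl)oxy]dimethylsilane; 16 (E)-1-iodo-2-methyl-4-(2,6,6-trimethylcyclohex-1-en-1-yl)but-1-ene
Product: 19 tert-butyldimethyl{[(R)-2-methyl-2-[(1E,3E)-4-methyl-6-(2,6,6-trimethylcyclohex-1-en-1-yl)hexa-1,3-dien-1-yl]chroman-6-yl]oxy}silane, via alkenylzirconocene chloride 17 (not isolated), via alkenylzinc chloride 18 (not isolated)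
Conditions: 11, Cp2Zr(H)Cl (1.2 equiv), THF, rt, dark; ZnCl2 (1.2 equiv), 0 °C; then 16 (1.2 equiv), Pd(PPh3)4 (5 mol %), THF, rt
Reagents that add atoms: none
Why: Hydrozirconation followed by Negishi cross-coupling; Zr–H adds syn with zirconium on the terminal carbon, away from the quaternary centre, which fixes C1'=C2' as E, and after transmetalation to zinc the zerovalent palladium catalyst joins the two sp2 carbons with retention at both. The medium contains no acid and no strong base.

Step 12
Reactants: 19 tert-butyldimethyl{[(R)-2-methyl-2-[(1E,3E)-4-methyl-6-(2,6,6-trimethylcyclohex-1-en-1-yl)hexa-1,3-dien-1-yl]chroman-6-yl]oxy}silane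
Product: 20 (R)-2-methyl-2-[(1E,3E)-4-methyl-6-(2,6,6-trimethylcyclohex-1-en-1-yl)hexa-1,3-dien-1-yl]chroman-6-ol
Conditions: Bu4NF (1.2 equiv), AcOH (1.2 equiv), THF, 0 °C, argon
Reagents that add atoms: none
Why: Fluoride desilylation of an aryl silyl ether, driven by the Si–F bond; the acetic acid buffer keeps the phenol protonated, which guards against air oxidation of the phenoxide, and the medium is not acidic enough to ionise the C2–O1 bond.

## Compound list

1 | 2,5-dihydroxybenzaldehyde | O=Cc1cc(O)ccc1O | starting material
2 | 5-(tert-butyldimethylsilyloxy)-2-hydroxybenzaldehyde | O=Cc1cc(O[Si](C)(C)C(C)(C)C)ccc1O | intermediate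
3 | 4-(tert-butyldimethylsilyloxy)-2-vinylphenol | C=Cc1cc(O[Si](C)(C)C(C)(C)C)ccc1O | intermediate
4 | methyl (R)-lactate | C[C@@H](O)C(=O)OC | starting material
5 | methyl (S)-2-[4-(tert-butyldimethylsilyloxy)-2-vinylphenoxy]propanoate | COC(=O)[C@H](C)Oc1ccc(O[Si](C)(C)C(C)(C)C)cc1C=C | intermediate
6 | methyl (S)-2-[2-[2-(9-borabicyclo[3.3.1]nonan-9-yl)ethyl]-4-(tert-butyldimethylsilyloxy)phenoxy]propanoate | COC(=O)[C@H](C)Oc1ccc(O[Si](C)(C)C(C)(C)C)cc1CCB1C2CCCC1CCC2 | intermediate (not isolated)
7 | methyl (S)-2-[4-(tert-butyldimethylsilyloxy)-2-(2-hydroxyethyl)phenoxy]propanoate | COC(=O)[C@H](C)Oc1ccc(O[Si](C)(C)C(C)(C)C)cc1CCO | intermediate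
8 | methyl (S)-2-[2-(2-bromoethyl)-4-(tert-butyldimethylsilyloxy)phenoxy]propanoate | COC(=O)[C@H](C)Oc1ccc(O[Si](C)(C)C(C)(C)C)cc1CCBr | intermediate
9 | methyl (R)-6-(tert-butyldimethylsilyloxy)-2-methylchroman-2-carboxylate | COC(=O)[C@@]1(C)CCc2cc(O[Si](C)(C)C(C)(C)C)ccc2O1 | intermediate
10 | (R)-6-(tert-butyldimethylsilyloxy)-2-methylchroman-2-carbaldehyde | O=C[C@@]1(C)CCc2cc(O[Si](C)(C)C(C)(C)C)ccc2O1 | intermediate
11 | (R)-tert-butyl[(2-ethynyl-2-methylchroman-6-yl)oxy]dimethylsilane | C#C[C@@]1(C)CCc2cc(O[Si](C)(C)C(C)(C)C)ccc2O1 | intermediate
12 | dihydro-β-ionone, 4-(2,6,6-trimethylcyclohex-1-en-1-yl)butan-2-one | CC(=O)CCC1=C(C)CCCC1(C)C | starting material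
13 | diethyl 4-(2,6,6-trimethylcyclohex-1-en-1-yl)but-1-en-2-yl phosphate | C=C(CCC1=C(C)CCCC1(C)C)OP(=O)(OCC)OCC | intermediate (not isolated)
14 | 4-(2,6,6-trimethylcyclohex-1-en-1-yl)but-1-yne | C#CCCC1=C(C)CCCC1(C)C | intermediate
15 | dimethyl[(E)-2-methyl-4-(2,6,6-trimethylcyclohex-1-en-1-yl)but-1-en-1-yl]alane | C[Al](C)/C=C(\C)CCC1=C(C)CCCC1(C)C | intermediate (not isolated)
16 | (E)-1-iodo-2-methyl-4-(2,6,6-trimethylcyclohex-1-en-1-yl)but-1-ene | I/C=C(\C)CCC1=C(C)CCCC1(C)C | intermediate
17 | chlorobis(cyclopentadienyl){(E)-2-[(R)-6-(tert-butyldimethylsilyloxy)-2-methylchroman-2-yl]vinyl}zirconium (cyclopentadienyl rings written σ-bonded) | Cl[Zr](C1C=CC=C1)(C1C=CC=C1)/C=C/[C@@]2(C)CCc3cc(O[Si](C)(C)C(C)(C)C)ccc3O2 | intermediate (not isolated)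
18 | chloro{(E)-2-[(R)-6-(tert-butyldimethylsilyloxy)-2-methylchroman-2-yl]vinyl}zinc | Cl[Zn]/C=C/[C@@]1(C)CCc2cc(O[Si](C)(C)C(C)(C)C)ccc2O1 | intermediate (not isolated)
19 | tert-butyldimethyl{[(R)-2-methyl-2-[(1E,3E)-4-methyl-6-(2,6,6-trimethylcyclohex-1-en-1-yl)hexa-1,3-dien-1-yl]chroman-6-yl]oxy}silane | CC1=C(CC/C(C)=C/C=C/[C@@]2(C)CCc3cc(O[Si](C)(C)C(C)(C)C)ccc3O2)C(C)(C)CCC1 | intermediate
20 | (R)-2-methyl-2-[(1E,3E)-4-methyl-6-(2,6,6-trimethylcyclohex-1-en-1-yl)hexa-1,3-dien-1-yl]chroman-6-ol | CC1=C(CC/C(C)=C/C=C/[C@@]2(C)CCc3cc(O)ccc3O2)C(C)(C)CCC1 | target

## Step count and risk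

Total step count: 12 (ten on the chroman line, two on the terpenoid line).
Longest linear sequence: 10 steps (1 to 20 through steps 1–8, 11 and 12).

Least certain steps:

**Step 6 (key step).** The most likely failure is loss of the axial chirality by rotation about the aryl C–O bond before the C–C bond forms, which would erode the enantiomeric purity. The ring has only one ortho substituent, and displacing bromide is intrinsically slower than the conjugate additions for which such enolates are known to hold their chirality. A relay in the opposite sense and base-induced loss of HBr are further possibilities. Fallback: set out from 8 and close ring B without regard to chirality (KN(SiMe3)2, THF, 0 °C) to racemic methyl 6-(tert-butyldimethylsilyloxy)-2-methylchroman-2-carboxylate F1. The enantiomers would then be separated by preparative chromatography on a chiral stationary phase (amylose tris(3,5-dimethylphenylcarbamate), supercritical CO2/2-propanol). The R enantiomer is 9, where the route is rejoined, and methyl (S)-6-(tert-butyldimethylsilyloxy)-2-methylchroman-2-carboxylate F2 is set aside. This resolution serves whichever way and however well the relay goes.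

**Step 11.** Hydrozirconation next to the quaternary centre may be incomplete, and the alkenylmetal may be protonated before it couples. Homocoupling of the iodide and palladium-induced isomerisation of the diene are also possible. Fallback: set out from 11 and add pinacolborane across the alkyne with catalytic Cp2Zr(H)Cl and Et3N to give the isolable tert-butyldimethyl{[(R)-2-methyl-2-[(E)-2-(4,4,5,5-tetramethyl-1,3,2-dioxaborolan-2-yl)vinyl]chroman-6-yl]oxy}silane F5. This would be purified and joined to 16 by Suzuki–Miyaura coupling (Pd(PPh3)4, aq. K3PO4, THF, 50 °C), returning to the route at 19.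

**Step 2.** Olefination of an aldehyde that carries a phenoxide may be slow, and during it the silyl group may move between phenoxide oxygens or the vinylphenol may polymerise. Fallback: set out from 2 and reverse the order. Mitsunobu etherification of 2 with 4 (PPh3, DIAD, THF) would give methyl (S)-2-[4-(tert-butyldimethylsilyloxy)-2-formylphenoxy]propanoate F3. Methylenation with one equivalent of pre-formed Ph3P=CH2 at −78 °C, quenched cold, would return to the route at 5. The ylide is a much weaker base than the ester enolate, and addition to the aldehyde is fast at that temperature, so the lactate centre should survive.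

**Step 8.** Addition of the lithiated diazo reagent to the hindered aldehyde may be slow, and the alkylidene carbene may be diverted into C–H insertion instead of the hydride shift. Fallback: set out from 10 and use the Corey–Fuchs sequence. CBr4 and PPh3 in CH2Cl2 at 0 °C would give (R)-tert-butyl{[2-(2,2-dibromovinyl)-2-methylchroman-6-yl]oxy}dimethylsilane F4. n-BuLi (2.1 equiv) in THF at −78 °C, then water, would return to the route at 11.

**Step 7.** Over-reduction may occur if the aluminium hemiacetal collapses before the hydride is consumed. Fallback: set out from 9, reduce fully with LiBH4 in THF to [(R)-6-(tert-butyldimethylsilyloxy)-2-methylchroman-2-yl]methanol F6, and oxidise with Dess–Martin periodinane (NaHCO3, CH2Cl2), returning to the route at 10.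

## Further compounds

F1 | step 6 | methyl 6-(tert-butyldimethylsilyloxy)-2-methylchroman-2-carboxylate (racemate) | COC(=O)C1(C)CCc2cc(O[Si](C)(C)C(C)(C)C)ccc2O1
F2 | step 6 | methyl (S)-6-(tert-butyldimethylsilyloxy)-2-methylchroman-2-carboxylate | COC(=O)[C@]1(C)CCc2cc(O[Si](C)(C)C(C)(C)C)ccc2O1
F3 | step 2 | methyl (S)-2-[4-(tert-butyldimethylsilyloxy)-2-formylphenoxy]propanoate | COC(=O)[C@H](C)Oc1ccc(O[Si](C)(C)C(C)(C)C)cc1C=O
F4 | step 8 | (R)-tert-butyl{[2-(2,2-dibromovinyl)-2-methylchroman-6-yl]oxy}dimethylsilane | BrC(Br)=C[C@@]1(C)CCc2cc(O[Si](C)(C)C(C)(C)C)ccc2O1
F5 | step 11 | tert-butyldimethyl{[(R)-2-methyl-2-[(E)-2-(4,4,5,5-tetramethyl-1,3,2-dioxaborolan-2-yl)vinyl]chroman-6-yl]oxy}silane | CC1(C)OB(/C=C/[C@@]2(C)CCc3cc(O[Si](C)(C)C(C)(C)C)ccc3O2)OC1(C)C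
F6 | step 7 | [(R)-6-(tert-butyldimethylsilyloxy)-2-methylchroman-2-yl]methanol | OC[C@@]1(C)CCc2cc(O[Si](C)(C)C(C)(C)C)ccc2O1
A1 | alternative 1 | (R)-2-methyl-6-(trimethylsilyloxy)-2-vinylchroman | C=C[C@@]1(C)CCc2cc(O[Si](C)(C)C)ccc2O1
A2 | alternative 1 | pentacarbonyl{1-[(R)-3-methylhept-1-en-6-yn-3-yloxy]prop-2-en-1-ylidene}chromium | C=CC(O[C@@](C)(C=C)CCC#C)=[Cr](=C=O)(=C=O)(=C=O)(=C=O)=C=O
A3 | alternative 1 | (R)-3-methylhept-1-en-6-yn-3-ol | C=C[C@](C)(O)CCC#C
A4 | alternative 1 | (R)-linalool | C=C[C@](C)(O)CCC=C(C)C
A5 | alternative 2 | (S)-6-benzyloxy-2-methyl-2-vinyl-2H-chromene | C=C[C@@]1(C)C=Cc2cc(OCc3ccccc3)ccc2O1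
A6 | alternative 2 | 4-benzyloxy-1-[(3-methylpenta-1,4-dien-3-yl)oxy]-2-vinylbenzene | C=CC(C)(C=C)Oc1ccc(OCc2ccccc2)cc1C=C
A7 | alternative 3 | (S)-2-methyl-6-(triisopropylsilyloxy)-2-vinylchroman-3-one | C=C[C@@]1(C)C(=O)Cc2cc(O[Si](C(C)C)(C(C)C)C(C)C)ccc2O1
A8 | alternative 3 | (S)-2-methyl-5-(triisopropylsilyloxy)-2-vinylbenzofuran-3(2H)-one | C=C[C@@]1(C)C(=O)c2cc(O[Si](C(C)C)(C(C)C)C(C)C)ccc2O1
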